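Per millimolar of charge is the unit I reckon in, since the six flasks share their time and differ in their charge.

| flask | substrate | remark | time |
|---|---|---|---|
| Wednesday's | 6.4 mM | run made earlier |  |
| Saturday's | 64 mM | run made earlier |  |
| alpha | 80 mM |  | 40 h |
| delta | 15 mM |  | 40 h |
| epsilon | 30 mM |  | 40 h |
| beta | 8.0 mM |  | 40 h |
| gamma | 40 mM |  | 40 h |
| eta | 21 mM |  | 40 h |

| run | time / h | target / % | side product / % |
|---|---|---|---|
| Wednesday's | 2.50 | 2.9 | 1.7 |
| Wednesday's | 5.00 | 6.6 | 4.0 |
| Wednesday's | 12.0 | 11.6 | 6.9 |
| Wednesday's | 30.0 | 12.3 | 9.7 |
| Saturday's | 8.00 | 6.8 | 33.8 |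
| Saturday's | 15.0 | 6.9 | 39.2 |
| Saturday's | 20.0 | 7.4 | 41.3 |
| Saturday's | 30.0 | 7.4 | 44.6 |

(readings scatter by 0.5 percentage points)

- percentages count the substrate that a species holds: one side product counts as two
- a reading or a percentage of target counts all its forms, free or not

* all flasks from highest to lowest share of target in all that became target or side product, at 40 h (alpha / delta / epsilon / beta / gamma / eta)
* the share of target in all that became target or side product of the flask you put first, at 40 h
* the share of target in all that became target or side product of the flask you put last, at 40 h

Does the split move with the charge? Wednesday's last reading holds 0.789 of side product per unit of target and Saturday's 6.03, so ten times the charge raises that ratio by a factor of 7.64.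

Why nearly in step? Suppose side product needs substrate as a second partner and target does not: dividing one rate by the other then drops time out and leaves a ratio proportional to c(substrate). So I divide by the charge, and Wednesday's 0.123 mM⁻¹ is f, the selectivity factor, side product per unit of target per millimolar charged; Saturday's reading gives 0.0942 mM⁻¹. The share of target is then one over one plus f times the charge.

Can f reorder the flasks? As read, it shifts by a factor of 1.31 across the tenfold span, less than the 1.33 between the closest charges, so I rank by charge, though the scatter of the readings could close a margin that narrow. With the nearer run's f, I get 50.4% for beta and 11.7% for alpha. Both ratios still climb in the last readings, Wednesday's from 0.595 at 12.0 h to 0.789 at 30.0 h and Saturday's from 5.58 at 20.0 h to 6.03 at 30.0 h, so I take both shares to lean high.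

The forecast gives beta > delta > eta > epsilon > gamma > alpha, with 49% (44% to 55%) and 12% (9% to 14%): “I expect the order to be monotonic in concentration, but that is an assumption.”

The flasks give beta > delta > eta > epsilon > gamma > alpha, with 47.4% and 10.7%.

    substrate ⇌ intermediate A (K = 0.920, k = 0.270 h⁻¹)
    substrate ⇌ intermediate B (K = 5.70, k = 0.170 h⁻¹)
    intermediate A ⇌ target (K = 1.10, k = 0.0670 h⁻¹)
    substrate + target ⇌ idle adduct, settled at all times (K = 30.0 M⁻¹)
    substrate + intermediate A → side product (k = 7.50 M⁻¹ h⁻¹)

Beta's own f at 40.0 h comes to 0.139 mM⁻¹, against the 0.123 mM⁻¹ read from Wednesday's run at 30.0 h. Beta's recipe at 3.2 mM reckons to 71.8% with 0.123 mM⁻¹ and stands at 68.4%. Beta's share has moved 5 points at 9.93 mM of substrate, or at 56.9 h with the charge held, which puts it below the forecast's low end for beta. In beta, the forward step from intermediate A to target uses it 2.9 times as fast as the step to side product at 2.87 h. That ratio reaches 11 at 40.0 h, yet the step to target has 83% of its turnover behind it by 8.00 h.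

The earlier runs and the new flask were computed with constants of no real substance, and the scatter is random.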